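The runs are calculated with constants of no real substance; the scatter is artificial.

The ratio of bis adduct to mono adduct at the last reading is 1.34 in birch and 17.3 in alder, so don't interpolate on the pair as it stands. Split it into a large term and a correction.

in all of them: solid substrate 0.020 M
- birch: reagent 1.4 equiv (fed, over 40 min); run made earlier
- alder: reagent 2.5 equiv (fed, over 40 min); run made earlier
- eta: reagent 4.00 equiv (fed, over 40 min); time 12 h
- gamma: reagent 2.00 equiv (fed, over 40 min); time 12 h

| run | time / h | bis adduct / % | mono adduct / % |
|---|---|---|---|
| birch | 1.00 | 0.9 | 5.6 |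
| birch | 1.50 | 1.7 | 8.7 |
| birch | 2.50 | 4.5 | 14.6 |
| birch | 4.00 | 9.2 | 20.2 |
| birch | 8.00 | 15.9 | 18.6 |
| birch | 12.0 | 20.7 | 15.5 |
| alder | 2.00 | 6.9 | 13.0 |
| alder | 4.00 | 21.6 | 15.9 |
| alder | 6.00 | 31.8 | 10.0 |
| alder | 8.00 | 38.9 | 6.4 |
| alder | 10.0 | 43.4 | 4.0 |
| alder | 12.0 | 48.4 | 2.8 |

(readings scatter by 0.3 percentage points)

- solid, in amounts per volume of the solution: solid substrate
- the analysis behind the earlier runs scatters by 0.3 percentage points, standard deviation
- at the start none of the solid substrate is in solution

1. which of these holds the largest part of the solid substrate at the end of eta (bis adduct / other mono adduct / solid substrate / mono adduct)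
2. which of these holds the largest part of the solid substrate at the end of gamma (bis adduct / other mono adduct / solid substrate / mono adduct)
3. amount of bis adduct at the end of gamma, in percent of the solid substrate charged

Define the pool P as bis adduct plus mono adduct, in percent of the solid substrate charged. At 12.0 h, P reads 36.2% in birch and 51.2% in alder. Gamma's 2.00 equiv of reagent lies 0.545 of the way from birch to alder, at the same substrate concentration. Interpolate on that basis: the end pool of gamma comes to 44.4%.

Now bracket bis adduct in gamma with two extremes. With no mono adduct left, bis adduct equals the pool, 44.4%. With mono adduct as high as in birch, bis adduct is 28.9%. Gamma carries more reagent than birch, so place it between them. Treat mono adduct as pseudo-first-order in reagent and interpolate its logarithm to a reckoned 6.09%. My figure for bis adduct is therefore 38.3%. The rest of the charge, about 55.6%, I assign to other mono adduct, which was never read, and that is more than my bis adduct.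

The forecast gives 35.5% for gamma, with other mono adduct largest there and bis adduct largest in eta: “Interpolating the 12 h bis between 20.7% (1.4 equiv) and 48.4% (2.5 equiv) gives about 35% at 2.0 equiv.” My figure stands 2.8 percentage points above it.

Gamma ends with 38.2% bis adduct and 54.3% other mono adduct; eta ends with 65.1% bis adduct.

    starting material + reagent → mono adduct + by-product (k = 0.00880 M⁻¹ s⁻¹)
    starting material + reagent → other mono adduct + by-product (k = 0.0170 M⁻¹ s⁻¹)
    reagent + mono adduct → bis adduct + by-product (k = 0.00300 M⁻¹ s⁻¹)
    reagent + other mono adduct → bis adduct + by-product (k = 3.30 × 10⁻⁴ M⁻¹ s⁻¹)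
    solid substrate ⇌ starting material, rate k5*(cs5 - [starting material]) while solid is left; crystals form when [starting material] > cs5 (solubility = 8.60 mM, k = 2.80 × 10⁻⁴ s⁻¹)
    mono adduct ⇌ isomer of the product (K = 0.140, k = 8.10 × 10⁻⁴ s⁻¹)

Gamma's pool ends at 44.8% against the reckoned 44.4%. Carry the pool to the neighbour flask, gamma at 0.0050 M substrate with the same equivalents. Its reagent charge, 0.0100 M, lies below birch's 0.0280 M, outside the span of the two runs, and the line through birch and alder, run on in reagent concentration, gives a pool of 23.9%. The neighbour ends with 61.9% other mono adduct, 18.7% mono adduct and 16.5% bis adduct, a pool of 35.1%.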